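**Strategy.** The synthesis rests on reading the acylated 4,4-dimethylcyclohexanetrione (filicinic acid) ring as a folded tetraketide. Its ring carbonyl carbon lying between the C(CH3)2 carbon and the isobutyryl-bearing carbon is the ester carbon, and the isobutyryl-bearing carbon the doubly activated methylene, of a linear 2,2-dimethyl-3,5,7-triketo ester. A biomimetic Claisen (Dieckmann-type) cyclisation, the ring closure of acylphloroglucinol biosynthesis, joins these two atoms; the quaternary carbon blocks the competing aldol mode. The triketo ester arises in the same flask from a β-diketone dianion and dimethyl dimethylmalonate, so one operation delivers isobutyrylfilicinic acid. A Mannich-derived methylene then links it to a 2-O-prenylated phlorobenzophenone.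

Key step: step 1

Remark on the chemistry: sarothralin has no stereocentre, so no configuration has to be set. The filicinic acid ring and its precursors are written in the dienol tautomer of the target structure; these tautomers interconvert freely.

**Step 1**
Reactants: 1 5-methylhexane-2,4-dione; 2 dimethyl 2,2-dimethylpropanedioate
Product: 4 isobutyrylfilicinic acid, via triketo ester 3 (not isolated)
Conditions: 1 (2.0 equiv), LiN(i-Pr)2 (4.1 equiv), THF, −78 to 0 °C; 2 (1.0 equiv), −78 °C to rt; then NaOMe, MeOH, 65 °C; 1 M HCl
Reagents that add atoms: none
Why: Double deprotonation of 1 gives the 1,3-dianion, whose terminal carbanion (formed at the methyl group, not at the hindered isopropyl methine) acylates one ester of 2 in a crossed Claisen condensation to give the dianion of 3; on warming in methoxide the C6 carbanion of 3, flanked by the C5 and C7 carbonyls, attacks the C1 ester carbonyl, methoxide leaves and the new tricarbonyl system is deprotonated irreversibly. The closest known reaction type is the Claisen (Dieckmann-type) cyclisation of 3,5,7-triketo esters to acylphloroglucinols, the ring closure used by chalcone-synthase-type polyketide synthases. The six-membered carbocycle closes in a 6-(enolendo)-exo-trig mode by forming the bond between the former ester carbon and the carbon that carries the isobutyryl group. No stereocentre is created. The step needs C-acylation at C6 in preference to the aldol (resorcylate) mode, to lactonisation through the C5 enolate oxygen and to a second intermolecular acylation: the quaternary C2 has no proton and cannot act as an aldol donor, the gem-dimethyl group favours the folded conformer, O-acylation is reversible under methoxide whereas the Claisen product is removed as its stabilised anion, and the dianionic charge of 3 shields its remaining hindered ester from a second dianion.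

**Step 2**
Reactants: 4 isobutyrylfilicinic acid
Product: 5 4-[(dimethylamino)methyl]-3,5-dihydroxy-6,6-dimethyl-2-(2-methylpropanoyl)cyclohexa-2,4-dien-1-one (Mannich base of 4)
Conditions: Me2N=CH2 I (1.05 equiv), CH2Cl2, 0 °C to rt; aq NaHCO3
Reagents that add atoms: N,N-dimethylmethylideneammonium iodide, C[N+](C)=C.[I-]
Why: Mannich reaction: the single unsubstituted ring carbon of 4, flanked by two enolised carbonyl carbons, is the only nucleophilic CH and adds to the preformed iminium ion, so one aminomethyl compound (a betaine after the bicarbonate wash) should form.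

**Step 3**
Reactants: 6 2,4,6-trihydroxybenzophenone
Product: 7 [2-hydroxy-4,6-bis(tert-butyldimethylsilyloxy)phenyl](phenyl)methanone
Conditions: TBSCl (2.2 equiv), imidazole (4.5 equiv), DMF, 0 °C to rt
Reagents that add atoms: tert-butyldimethylsilyl chloride, CC(C)(C)[Si](C)(C)Cl
Why: Silylation of phenols: the para hydroxyl and one of the two equivalent ortho hydroxyls react, whereas the last ortho hydroxyl is locked in a hydrogen bond to the benzoyl oxygen, the usual outcome for 2,4,6-trihydroxyaryl ketones with two equivalents of silyl chloride.

**Step 4**
Reactants: 7 [2-hydroxy-4,6-bis(tert-butyldimethylsilyloxy)phenyl](phenyl)methanone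
Product: 8 [2,4-bis(tert-butyldimethylsilyloxy)-6-(3-methylbut-2-enyloxy)phenyl](phenyl)methanone
Conditions: 3-methylbut-2-en-1-ol (1.5 equiv), PPh3 (1.5 equiv), DIAD (1.5 equiv), THF, 0 °C to rt
Reagents that add atoms: 3-methylbut-2-en-1-ol, CC(C)=CCO
Why: Mitsunobu etherification of the remaining chelated phenol with the primary allylic alcohol proceeds under neutral conditions by SN2 attack at the oxyphosphonium carbon, which keeps both silyl ethers in place and gives the linear 3-methylbut-2-enyl ether.

**Step 5**
Reactants: 8 [2,4-bis(tert-butyldimethylsilyloxy)-6-(3-methylbut-2-enyloxy)phenyl](phenyl)methanone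
Product: 9 [2,4-dihydroxy-6-(3-methylbut-2-enyloxy)phenyl](phenyl)methanone
Conditions: Bu4NF (2.2 equiv), AcOH (2.2 equiv), THF, 0 °C
Reagents that add atoms: none
Why: Fluoride cleaves both aryl silicon–oxygen bonds (desilylation), the acetic acid buffer protonates the phenoxides as they form, and the allylic ether and the diaryl ketone are inert.

**Step 6**
Reactants: 5 Mannich base of isobutyrylfilicinic acid; 9 [2,4-dihydroxy-6-(3-methylbut-2-enyloxy)phenyl](phenyl)methanone
Product: 11 sarothralin, via methylene trione 10 (not isolated)
Conditions: 9 (1.5 equiv), 5 added in portions, NaOAc (0.2 equiv), MeCN, 60 °C; 0.5 M HCl wash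
Reagents that add atoms: none
Why: E1cB loss of dimethylamine from the betaine 5 gives the 2-methylene-1,3-dicarbonyl acceptor 10, which undergoes Michael-type Friedel–Crafts C-alkylation by the phenoxide of 9 at the ring carbon between its two free hydroxyls (ortho to both oxygens, less hindered than the carbon beside the prenyl ether, product held by two O–H···O bonds across the bridge, and the addition is reversible so this isomer should accumulate), the established way of joining filicinic acids to acylphloroglucinols through a methylene bridge.

**Compound list**

1 | 5-methylhexane-2,4-dione | CC(C)C(=O)CC(C)=O | starting material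
2 | dimethyl 2,2-dimethylpropanedioate (dimethyl dimethylmalonate) | COC(=O)C(C)(C)C(=O)OC | starting material
3 | methyl 2,2,8-trimethyl-3,5,7-trioxononanoate (triketo ester) | COC(=O)C(C)(C)C(=O)CC(=O)CC(=O)C(C)C | intermediate
4 | isobutyrylfilicinic acid, 3,5-dihydroxy-6,6-dimethyl-2-(2-methylpropanoyl)cyclohexa-2,4-dien-1-one | CC(C)C(=O)C1=C(O)C=C(O)C(C)(C)C1=O | intermediate
5 | 4-[(dimethylamino)methyl]-3,5-dihydroxy-6,6-dimethyl-2-(2-methylpropanoyl)cyclohexa-2,4-dien-1-one | CC(C)C(=O)C1=C(O)C(CN(C)C)=C(O)C(C)(C)C1=O | intermediate
6 | 2,4,6-trihydroxybenzophenone | O=C(c1ccccc1)c1c(O)cc(O)cc1O | starting material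
7 | [2-hydroxy-4,6-bis(tert-butyldimethylsilyloxy)phenyl](phenyl)methanone | CC(C)(C)[Si](C)(C)Oc1cc(O)c(C(=O)c2ccccc2)c(O[Si](C)(C)C(C)(C)C)c1 | intermediate
8 | [2,4-bis(tert-butyldimethylsilyloxy)-6-(3-methylbut-2-enyloxy)phenyl](phenyl)methanone | CC(C)=CCOc1cc(O[Si](C)(C)C(C)(C)C)cc(O[Si](C)(C)C(C)(C)C)c1C(=O)c1ccccc1 | intermediate
9 | [2,4-dihydroxy-6-(3-methylbut-2-enyloxy)phenyl](phenyl)methanone | CC(C)=CCOc1cc(O)cc(O)c1C(=O)c1ccccc1 | intermediate
10 | 3-hydroxy-6,6-dimethyl-4-methylidene-2-(2-methylpropanoyl)cyclohex-2-ene-1,5-dione (methylene trione) | CC(C)C(=O)C1=C(O)C(=C)C(=O)C(C)(C)C1=O | intermediate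
11 | sarothralin | CC(C)=CCOc1cc(O)c(CC2=C(O)C(C)(C)C(=O)C(C(=O)C(C)C)=C2O)c(O)c1C(=O)c1ccccc1 | target

**Totals**

Total step count: 6. Longest linear sequence: 4 steps (steps 3, 4, 5 and 6); the other branch (steps 1 and 2) joins at step 6.

**Steps most likely to fail**

Step 1 (key step). A second dianion may acylate the remaining ester before ring closure, proton transfer may quench the dianion, or closure onto the hindered ester may stay incomplete in the one-flask sequence. The fallback separates chain assembly from ring closure; it sets out from 2 and comes back at 4. Half-saponification of 2 (KOH, 1.0 equiv, MeOH) would give 3-methoxy-2,2-dimethyl-3-oxopropanoic acid F1. Activation with 1,1'-carbonyldiimidazole and reaction with N,O-dimethylhydroxylamine hydrochloride would give the N-methoxy-N-methylamide methyl 3-[methoxy(methyl)amino]-2,2-dimethyl-3-oxopropanoate F2. The dianion of 1 would be acylated by F2 at −78 °C, where the chelated tetrahedral adduct stops the reaction at 3 and leaves the ester untouched. Isolated 3 would then be closed in a separate Claisen cyclisation (NaOMe, MeOH, 65 °C) to 4.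

Step 6. Site selectivity between the two free ring carbons of 9 may be poor, and a second alkylation of the product may compete. The fallback blocks the para oxygen so that a single phenol directs the attack; it sets out from 9 and comes back at 11. Silylation of 9 with i-Pr3SiCl (1.05 equiv) and imidazole in DMF at 0 °C should touch only the non-hydrogen-bonded para hydroxyl and give [2-hydroxy-6-(3-methylbut-2-enyloxy)-4-(triisopropylsilyloxy)phenyl](phenyl)methanone F3. Heating F3 with 5 in toluene at 80 °C should deliver 10 to the carbon ortho to the one remaining phenol, which is hydrogen-bonded to the acceptor, while the other free carbon lies between two ethers, one of them bulky. This would give 4'-O-triisopropylsilyl sarothralin F4. Desilylation with Bu4NF and AcOH in THF at 0 °C then gives 11.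

Step 4. Activation of the permanently hydrogen-bonded phenol may be sluggish, and silyl transfer between oxygens or SN2′ attack may intervene. The fallback etherifies one of two equivalent ortho hydroxyls of a para-acylated benzophenone by a Williamson reaction; it sets out from 6 and comes back at 9. Pivaloyl chloride (1.0 equiv) and pyridine in CH2Cl2 at −20 °C should acylate the most acidic, non-hydrogen-bonded para hydroxyl and give 4-benzoyl-3,5-dihydroxyphenyl 2,2-dimethylpropanoate F5. 1-Bromo-3-methylbut-2-ene (1.05 equiv) and K2CO3 in acetone at rt should etherify one ortho hydroxyl, the second being deactivated by chelation once the first has reacted, to give 4-benzoyl-3-hydroxy-5-(3-methylbut-2-enyloxy)phenyl 2,2-dimethylpropanoate F6. Methanolysis of the aryl ester (K2CO3, MeOH, rt) then gives 9.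

**Further compounds**

F1 | step 1 | 3-methoxy-2,2-dimethyl-3-oxopropanoic acid | COC(=O)C(C)(C)C(=O)O
F2 | step 1 | methyl 3-[methoxy(methyl)amino]-2,2-dimethyl-3-oxopropanoate | COC(=O)C(C)(C)C(=O)N(C)OC
F3 | step 6 | [2-hydroxy-6-(3-methylbut-2-enyloxy)-4-(triisopropylsilyloxy)phenyl](phenyl)methanone | CC(C)=CCOc1cc(O[Si](C(C)C)(C(C)C)C(C)C)cc(O)c1C(=O)c1ccccc1
F4 | step 6 | 4'-O-triisopropylsilyl sarothralin | CC(C)=CCOc1cc(O[Si](C(C)C)(C(C)C)C(C)C)c(CC2=C(O)C(C)(C)C(=O)C(C(=O)C(C)C)=C2O)c(O)c1C(=O)c1ccccc1
F5 | step 4 | 4-benzoyl-3,5-dihydroxyphenyl 2,2-dimethylpropanoate | CC(C)(C)C(=O)Oc1cc(O)c(C(=O)c2ccccc2)c(O)c1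
F6 | step 4 | 4-benzoyl-3-hydroxy-5-(3-methylbut-2-enyloxy)phenyl 2,2-dimethylpropanoate | CC(C)=CCOc1cc(OC(=O)C(C)(C)C)cc(O)c1C(=O)c1ccccc1
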